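You have to pick the temperature for a 50 min flask of 0.020 M substrate, and the earlier runs seem to argue both ways.

| setting | blue | ochre | ash | larch | alder | birch |
|---|---|---|---|---|---|---|
| substrate | 0.010 M | 0.015 M | 0.020 M | 0.020 M | 0.020 M | 0.020 M |
| temperature | 35 °C | 70 °C | 80 °C | 100 °C | 40 °C | 60 °C |
| remark | run made earlier | run made earlier |  |  |  |  |
| time |  |  | 50 min | 50 min | 50 min | 50 min |

| run | time / min | target / % |
|---|---|---|
| blue | 40.0 | 3.6 |
| blue | 120 | 9.1 |
| blue | 240 | 16.2 |
| blue | 360 | 21.4 |
| blue | 480 | 23.5 |
| ochre | 6.00 | 12.2 |
| ochre | 20.0 | 16.1 |
| ochre | 40.0 | 14.9 |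
| ochre | 60.0 | 14.1 |
| ochre | 80.0 | 12.8 |

(each reading ± 0.5 percentage points)

- percent here means substrate units held: one target or isomer of the product counts as two
- steps that have been proposed: 2 substrate <-> target; target <-> isomer of the product; substrate <-> dormant form

- the flask with the highest amount of target, in percent of the substrate charged ("all alike" if they lie within 1.5 percentage points) (ash / larch / alder / birch / all alike)
- final target, as a percentage of the substrate charged, in ash
- final target, as a percentage of the substrate charged, in larch
- final target, as a percentage of the substrate charged, in alder
- final target, as a percentage of the substrate charged, in birch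

Ochre at 70 °C held 12.2% target after 6.00 min, while blue at 35 °C held 3.6% after 40.0 min. Yet ochre's best reading is 16.1%, and blue's last is 23.5%. The quicker run holds less.

Blue's first reading gives 0.0373 for one number, the dose: the target share over the share not yet target, as the forward step by itself would leave them. For that step the dose grows in proportion to charge and to time. A dose of one is the even split, half the charge turned, and that is the zero of your scale.

Scaled by time from its first reading, blue's dose comes to 0.448 at its last reading. Ochre, scaled from its first reading, reaches 0.463 at 20.0 min. The doses match, and the forward step by itself would give about 30.9%. Speed is therefore not the gap: at equal dose the hotter run holds less, and ochre's readings sink to 12.8% by 80.0 min.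

Per unit of charge and time, ochre's dose beats blue's by a factor of 16.5. I spread that factor evenly over the degrees. My doses at 50 min are then 0.139 in alder, 0.693 in birch, 3.44 in ash and 17.1 in larch.

I treat alder as under kinetic control, so I expect 12.2% there. My dose for birch stands below one and my dose for ash above it. Birch is cooler than ochre, so I expect it above ochre's best reading but under its forward figure of 40.9%. Ash and larch are hotter than ochre, so I expect them below ochre's best reading. I choose birch.

The forecast also names birch, with 12% in ash, 5% in larch, 12% in alder and 24% in birch, and says “Birch is nearly at equilibrium”.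

The flask gives birch: 10.9% in ash, 1.71% in larch, 12.8% in alder and 26.2% in birch.

    2 substrate ⇌ target (K = 10.0 L mol⁻¹, k = 0.0440 L mol⁻¹ s⁻¹, Ea = 81.0 kJ mol⁻¹, ΔH = −70.0 kJ mol⁻¹)
    target ⇌ isomer of the product (K = 1.20, k = 0.00170 s⁻¹, Ea = 98.0 kJ mol⁻¹, ΔH = −73.0 kJ mol⁻¹)
    substrate ⇌ dormant form (K = 0.500, k = 3.40 × 10⁻⁴ s⁻¹, Ea = 108 kJ mol⁻¹, ΔH = 60.0 kJ mol⁻¹)
    (constants at 80 °C)

Larch shows what lies past one. Its dose of 17.1 is far above the even split, yet larch holds 1.71%. With the way back from target to substrate struck out, it holds 60.6%, so that way back is the main reason larch holds so little.

Now run birch at 35 °C, blue's temperature, so no heating factor enters. Scaling blue's dose by charge and time gives 0.0934, which means 8.54% target. The computed flask holds 8.36%.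

Readings and results were computed on assumed constants, and the scatter is random.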